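## Retrosynthetic overview

- The target comes from O-methylation of the tertiary quinol alcohol; the C5 enol ether comes from Saegusa dehydrogenation of a β-methoxy ketone, and the C2 propenyl group from Suzuki coupling of an α-iodoenone.
- The single stereocentre (C4) comes from a catalytic enantioselective desymmetrisation (boronic-acid oxa-Michael) of a prochiral 4-alkenyl p-quinol; the temporary C5 carbinol centre is erased later.
- The (E)-styrenyl side chain comes from ketone reduction and E1 elimination; the key C4–C bond comes from an intermolecular aldol addition of the lithium enolate of 1-(3,4-dimethoxyphenyl)propan-1-one to p-benzoquinone dimethyl monoketal.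
- The monoketal comes from oxidative dearomatisation of 4-methoxyphenol.
- Rings: no carbocycle is built. The six-membered ring is the dearomatised phenol ring (first event) and the aryl ring is bought; the only ring formed on the way is a transient dioxaborolane in the desymmetrisation.

The sense of induction in step 6 is not assigned in advance; the thiourea is used as the pseudo-enantiomer that gives the (4S,5S)-diol.

Convention: ring locants follow the target (C1 carbonyl, C2 propenyl-bearing, C4 quaternary, C5 methoxy-bearing).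

## Route

Step 1
Reactants: 1 4-methoxyphenol
Product: 2 4,4-dimethoxycyclohexa-2,5-dien-1-one
Conditions: PhI(OAc)2 (1.05 equiv), MeOH, 0 °C
Reagents that add atoms: methanol (CO)
Why: Hypervalent-iodine oxidative dearomatisation of a p-alkoxyphenol in methanol captures the solvent at the para carbon and gives the p-quinone monoketal, which has one free, non-enolisable carbonyl.

Step 2
Reactants: 3 1-(3,4-dimethoxyphenyl)propan-1-one; 2 4,4-dimethoxycyclohexa-2,5-dien-1-one
Product: 6 rac-1-(3,4-dimethoxyphenyl)-2-[4,4-dimethoxy-1-(trimethylsilyloxy)cyclohexa-2,5-dien-1-yl]propan-1-one, via lithium (Z)-enolate 4 (not isolated), via lithium aldolate 5 (not isolated)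
Conditions: LiN(iPr)2, THF, −78 °C; then 2, −78 °C; then Me3SiCl, −78 → −20 °C
Reagents that add atoms: chlorotrimethylsilane (C[Si](C)(C)Cl)
Why: Kinetic intermolecular aldol addition of the hard lithium enolate to the only carbonyl of the monoketal (1,2-addition at −78 °C), with O-silylation of the aldolate in the same flask to block retro-aldol; the side-chain methine centre is racemic and is erased in step 4, and the carbinol carbon is not yet stereogenic because its two ring arms are identical.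

Step 3
Reactants: 6 rac-1-(3,4-dimethoxyphenyl)-2-[4,4-dimethoxy-1-(trimethylsilyloxy)cyclohexa-2,5-dien-1-yl]propan-1-one
Product: 7 1-(3,4-dimethoxyphenyl)-2-[4,4-dimethoxy-1-(trimethylsilyloxy)cyclohexa-2,5-dien-1-yl]propan-1-ol (racemic diastereomer mixture)
Conditions: iBu2AlH, CH2Cl2, −78 °C; aq. KNaC4H4O6 (potassium sodium tartrate) work-up
Reagents that add atoms: none
Why: Hydride reduction of the aryl ketone at −78 °C under aprotic conditions leaves the ketal, the diene and the silyl ether untouched and avoids base-induced 1,3-silyl migration; the new benzylic centre is uncontrolled and is erased in step 4.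

Step 4
Reactants: 7 1-(3,4-dimethoxyphenyl)-2-[4,4-dimethoxy-1-(trimethylsilyloxy)cyclohexa-2,5-dien-1-yl]propan-1-ol
Product: 9 {1-[(E)-1-(3,4-dimethoxyphenyl)prop-1-en-2-yl]-4,4-dimethoxycyclohexa-2,5-dien-1-yl}oxy(trimethyl)silane, via benzylic mesylate 8 (not isolated)
Conditions: MeSO2Cl, Et3N, CH2Cl2, −20 °C → rt
Reagents that add atoms: none
Why: Sulfonylation of the only free hydroxyl gives an electron-rich benzylic mesylate that ionises and loses the neighbouring methine proton (E1 elimination under amine buffering); both diastereomers of 7 converge on the E alkene because the aryl group turns away from the quaternary ring carbon.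

Step 5
Reactants: 9 {1-[(E)-1-(3,4-dimethoxyphenyl)prop-1-en-2-yl]-4,4-dimethoxycyclohexa-2,5-dien-1-yl}oxy(trimethyl)silane
Product: 10 4-[(E)-1-(3,4-dimethoxyphenyl)prop-1-en-2-yl]-4-hydroxycyclohexa-2,5-dien-1-one
Conditions: 1 M aq. HCl, THF, 0 °C → rt
Reagents that add atoms: water (O)
Why: Acetal hydrolysis and desilylation in one operation give the achiral, prochiral p-quinol, whose tertiary carbinol resists ionisation because the cation would be phenoxonium-like.

Step 6
Reactants: 10 4-[(E)-1-(3,4-dimethoxyphenyl)prop-1-en-2-yl]-4-hydroxycyclohexa-2,5-dien-1-one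
Product: 12 (4S,5S)-4-[(E)-1-(3,4-dimethoxyphenyl)prop-1-en-2-yl]-4,5-dihydroxycyclohex-2-en-1-one, via cyclic phenylboronate 11 (not isolated)
Conditions: PhB(OH)2 (1.5 equiv), the appropriate pseudo-enantiomer (9-epi-quinine or 9-epi-quinidine series) of 1-[3,5-bis(trifluoromethyl)phenyl]-3-(6′-methoxycinchonan-9-yl)thiourea (20 mol %), 4 Å molecular sieves, PhMe, rt; then pinacol, CH2Cl2, rt
Reagents that add atoms: phenylboronic acid (OB(O)c1ccccc1)
Why: Enantioselective desymmetrising intramolecular oxa-Michael addition: the quinol OH forms a boronic hemiester, the catalyst's quinuclidine activates the B–OH while its thiourea binds the dienone carbonyl, and the oxygen is delivered to one of the two enantiotopic β-carbons, necessarily cis to the C4–O bond, so C5 (S) and the now stereogenic C4 (S) are set together before pinacol transesterification frees the diol.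

Step 7
Reactants: 12 (4S,5S)-4-[(E)-1-(3,4-dimethoxyphenyl)prop-1-en-2-yl]-4,5-dihydroxycyclohex-2-en-1-one
Product: 13 (4S,5S)-4-[(E)-1-(3,4-dimethoxyphenyl)prop-1-en-2-yl]-4-hydroxy-5-methoxycyclohex-2-en-1-one
Conditions: Me3OBF4, 1,8-bis(dimethylamino)naphthalene, CH2Cl2, 0 °C → rt
Reagents that add atoms: trimethyloxonium tetrafluoroborate (C[O+](C)C.F[B-](F)(F)F)
Why: Meerwein-salt O-methylation under essentially neutral conditions alkylates the secondary hydroxyl selectively over the hindered tertiary one and avoids retro-oxa-Michael or retro-aldol loss of the β-oxygen; no stereocentre is touched.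

Step 8
Reactants: 13 (4S,5S)-4-[(E)-1-(3,4-dimethoxyphenyl)prop-1-en-2-yl]-4-hydroxy-5-methoxycyclohex-2-en-1-one
Product: 14 (4S,5S)-4-[(E)-1-(3,4-dimethoxyphenyl)prop-1-en-2-yl]-4-hydroxy-2-iodo-5-methoxycyclohex-2-en-1-one
Conditions: I2, pyridine/CH2Cl2 (1:1), 0 °C → rt
Reagents that add atoms: iodine (II)
Why: Johnson α-iodination (pyridine conjugate addition, iodination of the enolate, loss of pyridine) functionalises C2 of the only enone; the veratryl ring and the hindered styrene are inert to I2/pyridine.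

Step 9
Reactants: 14 (4S,5S)-4-[(E)-1-(3,4-dimethoxyphenyl)prop-1-en-2-yl]-4-hydroxy-2-iodo-5-methoxycyclohex-2-en-1-one; 15 (E)-prop-1-en-1-ylboronic acid
Product: 16 (4S,5S)-4-[(E)-1-(3,4-dimethoxyphenyl)prop-1-en-2-yl]-4-hydroxy-5-methoxy-2-[(E)-prop-1-en-1-yl]cyclohex-2-en-1-one
Conditions: PdCl2(PhCN)2 (5 mol %), AsPh3, Ag2O, THF/H2O (8:1), rt
Reagents that add atoms: none
Why: Suzuki–Miyaura coupling of an α-iodoenone with an alkenylboronic acid under silver-oxide promotion runs at room temperature with retention of the E geometry and is mild enough for the β-methoxy ketone.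

Step 10
Reactants: 16 (4S,5S)-4-[(E)-1-(3,4-dimethoxyphenyl)prop-1-en-2-yl]-4-hydroxy-5-methoxy-2-[(E)-prop-1-en-1-yl]cyclohex-2-en-1-one
Product: 17 (5S,6S)-5-[(E)-1-(3,4-dimethoxyphenyl)prop-1-en-2-yl]-6-methoxy-3-[(E)-prop-1-en-1-yl]-2,5-bis(trimethylsilyloxy)cyclohexa-1,3-diene
Conditions: Me3SiOTf, Et3N, CH2Cl2, −78 → 0 °C
Reagents that add atoms: trimethylsilyl trifluoromethanesulfonate (C[Si](C)(C)OS(=O)(=O)C(F)(F)F)
Why: Soft enolisation and silylation: C6 is the only enolisable position, so a single silyl dienol ether forms without a free enolate that could expel the β-methoxide, and the tertiary hydroxyl is silylated at the same time.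

Step 11
Reactants: 17 (5S,6S)-5-[(E)-1-(3,4-dimethoxyphenyl)prop-1-en-2-yl]-6-methoxy-3-[(E)-prop-1-en-1-yl]-2,5-bis(trimethylsilyloxy)cyclohexa-1,3-diene
Product: 19 (4S)-4-[(E)-1-(3,4-dimethoxyphenyl)prop-1-en-2-yl]-4-hydroxy-5-methoxy-2-[(E)-prop-1-en-1-yl]cyclohexa-2,5-dien-1-one, via silyl ether dienone 18 (not isolated)
Conditions: Pd(OAc)2 (1.2 equiv), MeCN, rt; then K2CO3 (cat.), MeOH, 0 °C
Reagents that add atoms: none
Why: Saegusa–Ito oxidation: the palladium enolate at C6 undergoes β-hydride elimination of the C5–H to give the β-methoxy enone with unambiguous regiochemistry, which erases the C5 centre and leaves C4 (S) as the only stereocentre; methanolysis then removes the tertiary silyl ether.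

Step 12
Reactants: 19 (4S)-4-[(E)-1-(3,4-dimethoxyphenyl)prop-1-en-2-yl]-4-hydroxy-5-methoxy-2-[(E)-prop-1-en-1-yl]cyclohexa-2,5-dien-1-one
Product: 21 (4S)-4-[(E)-1-(3,4-dimethoxyphenyl)prop-1-en-2-yl]-4,5-dimethoxy-2-[(E)-prop-1-en-1-yl]cyclohexa-2,5-dien-1-one, via sodium alkoxide 20 (not isolated)
Conditions: NaH, THF, 0 °C; then MeI, 0 °C → rt
Reagents that add atoms: iodomethane (CI)
Why: Williamson O-methylation of the tertiary alkoxide; the dienone has no enolisable hydrogen and the quaternary C4 cannot epimerise, so the (S) configuration is retained.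

## Compound list

1 | 4-methoxyphenol | COc1ccc(O)cc1 | starting material
2 | 4,4-dimethoxycyclohexa-2,5-dien-1-one | COC1(OC)C=CC(=O)C=C1 | intermediate
3 | 1-(3,4-dimethoxyphenyl)propan-1-one | CCC(=O)c1ccc(OC)c(OC)c1 | starting material
4 | lithium (Z)-1-(3,4-dimethoxyphenyl)prop-1-en-1-olate | C/C=C(\[O-])c1ccc(OC)c(OC)c1.[Li+] | intermediate
5 | lithium 1-[1-(3,4-dimethoxyphenyl)-1-oxopropan-2-yl]-4,4-dimethoxycyclohexa-2,5-dien-1-olate (racemic) | CC(C(=O)c1ccc(OC)c(OC)c1)C1([O-])C=CC(OC)(OC)C=C1.[Li+] | intermediate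
6 | rac-1-(3,4-dimethoxyphenyl)-2-[4,4-dimethoxy-1-(trimethylsilyloxy)cyclohexa-2,5-dien-1-yl]propan-1-one | CC(C(=O)c1ccc(OC)c(OC)c1)C1(O[Si](C)(C)C)C=CC(OC)(OC)C=C1 | intermediate
7 | 1-(3,4-dimethoxyphenyl)-2-[4,4-dimethoxy-1-(trimethylsilyloxy)cyclohexa-2,5-dien-1-yl]propan-1-ol (racemic diastereomer mixture) | CC(C(O)c1ccc(OC)c(OC)c1)C1(O[Si](C)(C)C)C=CC(OC)(OC)C=C1 | intermediate
8 | 1-(3,4-dimethoxyphenyl)-2-[4,4-dimethoxy-1-(trimethylsilyloxy)cyclohexa-2,5-dien-1-yl]propyl methanesulfonate | CC(C(OS(C)(=O)=O)c1ccc(OC)c(OC)c1)C1(O[Si](C)(C)C)C=CC(OC)(OC)C=C1 | intermediate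
9 | {1-[(E)-1-(3,4-dimethoxyphenyl)prop-1-en-2-yl]-4,4-dimethoxycyclohexa-2,5-dien-1-yl}oxy(trimethyl)silane | C[Si](C)(C)OC1(/C(C)=C/c2ccc(OC)c(OC)c2)C=CC(OC)(OC)C=C1 | intermediate
10 | 4-[(E)-1-(3,4-dimethoxyphenyl)prop-1-en-2-yl]-4-hydroxycyclohexa-2,5-dien-1-one | OC1(/C(C)=C/c2ccc(OC)c(OC)c2)C=CC(=O)C=C1 | intermediate
11 | (3aS,7aS)-7a-[(E)-1-(3,4-dimethoxyphenyl)prop-1-en-2-yl]-2-phenyl-3a,4-dihydro-1,3,2-benzodioxaborol-5(7aH)-one | O=C1C=C[C@@]2(/C(C)=C/c3ccc(OC)c(OC)c3)OB(c3ccccc3)O[C@H]2C1 | intermediate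
12 | (4S,5S)-4-[(E)-1-(3,4-dimethoxyphenyl)prop-1-en-2-yl]-4,5-dihydroxycyclohex-2-en-1-one | O=C1C=C[C@](O)(/C(C)=C/c2ccc(OC)c(OC)c2)[C@@H](O)C1 | intermediate
13 | (4S,5S)-4-[(E)-1-(3,4-dimethoxyphenyl)prop-1-en-2-yl]-4-hydroxy-5-methoxycyclohex-2-en-1-one | O=C1C=C[C@](O)(/C(C)=C/c2ccc(OC)c(OC)c2)[C@@H](OC)C1 | intermediate
14 | (4S,5S)-4-[(E)-1-(3,4-dimethoxyphenyl)prop-1-en-2-yl]-4-hydroxy-2-iodo-5-methoxycyclohex-2-en-1-one | O=C1C(I)=C[C@](O)(/C(C)=C/c2ccc(OC)c(OC)c2)[C@@H](OC)C1 | intermediate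
15 | (E)-prop-1-en-1-ylboronic acid | C/C=C/B(O)O | starting material
16 | (4S,5S)-4-[(E)-1-(3,4-dimethoxyphenyl)prop-1-en-2-yl]-4-hydroxy-5-methoxy-2-[(E)-prop-1-en-1-yl]cyclohex-2-en-1-one | C/C=C/C1=C[C@](O)(/C(C)=C/c2ccc(OC)c(OC)c2)[C@@H](OC)CC1=O | intermediate
17 | (5S,6S)-5-[(E)-1-(3,4-dimethoxyphenyl)prop-1-en-2-yl]-6-methoxy-3-[(E)-prop-1-en-1-yl]-2,5-bis(trimethylsilyloxy)cyclohexa-1,3-diene | C/C=C/C1=C[C@](O[Si](C)(C)C)(/C(C)=C/c2ccc(OC)c(OC)c2)[C@@H](OC)C=C1O[Si](C)(C)C | intermediate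
18 | (4S)-4-[(E)-1-(3,4-dimethoxyphenyl)prop-1-en-2-yl]-5-methoxy-2-[(E)-prop-1-en-1-yl]-4-(trimethylsilyloxy)cyclohexa-2,5-dien-1-one | C/C=C/C1=C[C@](O[Si](C)(C)C)(/C(C)=C/c2ccc(OC)c(OC)c2)C(OC)=CC1=O | intermediate
19 | (4S)-4-[(E)-1-(3,4-dimethoxyphenyl)prop-1-en-2-yl]-4-hydroxy-5-methoxy-2-[(E)-prop-1-en-1-yl]cyclohexa-2,5-dien-1-one | C/C=C/C1=C[C@](O)(/C(C)=C/c2ccc(OC)c(OC)c2)C(OC)=CC1=O | intermediate
20 | sodium (1S)-1-[(E)-1-(3,4-dimethoxyphenyl)prop-1-en-2-yl]-6-methoxy-4-oxo-3-[(E)-prop-1-en-1-yl]cyclohexa-2,5-dien-1-olate | C/C=C/C1=C[C@]([O-])(/C(C)=C/c2ccc(OC)c(OC)c2)C(OC)=CC1=O.[Na+] | intermediate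
21 | (4S)-4-[(E)-1-(3,4-dimethoxyphenyl)prop-1-en-2-yl]-4,5-dimethoxy-2-[(E)-prop-1-en-1-yl]cyclohexa-2,5-dien-1-one | C/C=C/C1=C[C@](OC)(/C(C)=C/c2ccc(OC)c(OC)c2)C(OC)=CC1=O | target

## Step count and risks

Total steps: 12. Longest linear sequence: 12 steps (from 1; compounds 3 and 15 are bought).

Three steps most likely to fail:

Step 2 (aldol addition and silyl trap). The ketone–ketone aldolate can revert or drift to conjugate addition before it is silylated. The fallback sets out from 2 and comes back at 6. Compound 2 is treated with the lithium enolate of N-methoxy-N-methylpropanamide (LiN(iPr)2, THF, −78 °C, then Me3SiCl), whose aldolate is much less prone to retro-aldol, to give rac-2-[4,4-dimethoxy-1-(trimethylsilyloxy)cyclohexa-2,5-dien-1-yl]-N-methoxy-N-methylpropanamide F1. Acyl substitution of F1 with 3,4-(MeO)2C6H3MgBr (THF, 0 °C) then gives 6; the chelated tetrahedral intermediate prevents over-addition.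

Step 6 (desymmetrisation). The hindered tertiary quinol OH may form the boronic hemiester slowly, or the enantioselectivity may be insufficient (the ee of 12 is checked and raised by recrystallisation). The fallback sets out from 10 and comes back at 12. A chiral-phosphoric-acid-catalysed hemiacetalisation/oxa-Michael cascade of 10 with 3-methylbutanal is run with 3,3′-bis(2,4,6-triisopropylphenyl)-1,1′-binaphthyl-2,2′-diyl hydrogen phosphate (the enantiomer that gives the S,S series, 10 mol %) and 4 Å molecular sieves in CH2Cl2. It gives the cis-fused dioxolane (3aS,7aS)-7a-[(E)-1-(3,4-dimethoxyphenyl)prop-1-en-2-yl]-2-(2-methylpropyl)-3a,4-dihydro-1,3-benzodioxol-5(7aH)-one F2, whose acetal is hydrolysed (1 M aq. HCl, THF, 0 °C) to 12.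

Step 11 (Saegusa oxidation). Loss of the β-methoxy group from the enol silane or palladium enolate, or sluggish β-hydride elimination towards an oxygen-bearing carbon, would lower the yield. The fallback sets out from 16 and comes back at 19, bypassing 17 and 18. Compound 16 is doubly deprotonated with LiN(SiMe3)2 (2.2 equiv, THF, −78 °C) and selenenylated with PhSeCl to give (4S,5R)-4-[(E)-1-(3,4-dimethoxyphenyl)prop-1-en-2-yl]-4-hydroxy-5-methoxy-6-(phenylselanyl)-2-[(E)-prop-1-en-1-yl]cyclohex-2-en-1-one F3 (C6 epimers; C4 and C5 spatially as in 16). Oxidation with H2O2/pyridine (CH2Cl2, 0 °C) gives the selenoxide (4S,5R)-4-[(E)-1-(3,4-dimethoxyphenyl)prop-1-en-2-yl]-4-hydroxy-5-methoxy-6-(phenylseleninyl)-2-[(E)-prop-1-en-1-yl]cyclohex-2-en-1-one F4, which undergoes syn-elimination below room temperature to 19.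

## Further compounds

F1 | step 2 | rac-2-[4,4-dimethoxy-1-(trimethylsilyloxy)cyclohexa-2,5-dien-1-yl]-N-methoxy-N-methylpropanamide | CC(C(=O)N(C)OC)C1(O[Si](C)(C)C)C=CC(OC)(OC)C=C1
F2 | step 6 | (3aS,7aS)-7a-[(E)-1-(3,4-dimethoxyphenyl)prop-1-en-2-yl]-2-(2-methylpropyl)-3a,4-dihydro-1,3-benzodioxol-5(7aH)-one | O=C1C=C[C@@]2(/C(C)=C/c3ccc(OC)c(OC)c3)OC(CC(C)C)O[C@H]2C1
F3 | step 11 | (4S,5R)-4-[(E)-1-(3,4-dimethoxyphenyl)prop-1-en-2-yl]-4-hydroxy-5-methoxy-6-(phenylselanyl)-2-[(E)-prop-1-en-1-yl]cyclohex-2-en-1-one | C/C=C/C1=C[C@](O)(/C(C)=C/c2ccc(OC)c(OC)c2)[C@@H](OC)C([Se]c2ccccc2)C1=O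
F4 | step 11 | (4S,5R)-4-[(E)-1-(3,4-dimethoxyphenyl)prop-1-en-2-yl]-4-hydroxy-5-methoxy-6-(phenylseleninyl)-2-[(E)-prop-1-en-1-yl]cyclohex-2-en-1-one | C/C=C/C1=C[C@](O)(/C(C)=C/c2ccc(OC)c(OC)c2)[C@@H](OC)C([Se](=O)c2ccccc2)C1=O
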